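5 questions stand on 4 flasks of one charge. The decision is whether that charge may be left as written, up to 20 h at 150 °C.

| setting | maple | north-east | north | south | north-west |
|---|---|---|---|---|---|
| substrate | 0.20 M | 0.10 M | 0.10 M | 0.10 M | 0.10 M |
| coupling partner | 0.080 M | 0.0800 M | 0.0800 M | 0.0800 M | 0.0800 M |
| scavenger | 0.12 M | 0.120 M | 0.120 M | 0.120 M | 0.120 M |
| temperature | 150 °C | 150 °C |  | 125 °C | 100 °C |
| remark | run made earlier |  | at 100 °C until 4.0 h, from then on at 150 °C |  |  |
| time |  | 20 h | 20 h | 20 h | 20 h |

- maple (time / min: single product / %): 30.0: 24.0; 60.0: 30.0; 90.0: 32.5; 120: 35.0

(standard deviation of a reading: 1 percentage point)

- which flask leads in amount of single product, in percent of the substrate charged ("all alike" within 1.5 percentage points) (north-east / north / south / north-west / all alike)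
- how much single product is there at the end, in percent of the substrate charged: north-east
- how much single product is there at the end, in percent of the substrate charged: north
- how much single product is there at the end, in percent of the substrate charged: south
- how much single product is there at the end, in percent of the substrate charged: north-west

- the earlier runs do not show what temperature does; that part of a forecast is a guess

Each single product takes one coupling partner. In the maple run [coupling partner] starts below [substrate], so the partner is the limiting reagent there, and the new charge keeps that order. The partner ceiling is charged [coupling partner] divided by charged [substrate], in percent of the substrate80.0%. The maple ceiling is 40.0%.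

As a working assumption made before the flasks are run, the ceiling is taken as the large part and the gap below it as a small correction. The last maple reading stands 5 percentage points below its ceiling, with a scatter of 1 point. That is 12.5% of the ceiling. The reckoning made here holds that share and puts north-east at 70.0%. It goes no further, since the earlier runs do not show what temperature does. But 20 h is ten times the last maple time, so the charge is run as written and each flask is held against the ceiling.

The forecast names north as leader. It gives 70% for north-east, 71% for north, 58% for south and 30% for north-west, on its own ground that “halving the substrate favours any competing partner loss”.

The flasks give 40.7% for north-east, 45.2% for north, 66.7% for south and 52.8% for north-west, and south leads. North-east stands 39 points below the ceiling, against the 10 points reckoned. That gap is half of the ceiling, so in north-east it is no small correction and the assumption fails.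

    substrate + coupling partner → single product + released group (k = 2.25 L mol⁻¹ h⁻¹, Ea = 66.0 kJ mol⁻¹)
    coupling partner + single product → double product + released group (k = 0.0706 L mol⁻¹ h⁻¹, Ea = 107 kJ mol⁻¹)
    coupling partner + double product → tris adduct + released group (k = 0.943 L mol⁻¹ h⁻¹, Ea = 93.0 kJ mol⁻¹)
    coupling partner + released group ⇌ idle adduct, settled at all times (K = 3250 L mol⁻¹, ΔH = −7.00 kJ mol⁻¹)
    scavenger + released group → scavenged by-product (k = 31.7 L mol⁻¹ h⁻¹, Ea = 81.0 kJ mol⁻¹)
    single product → over-reaction product (k = 1.83 × 10⁻⁴ h⁻¹, Ea = 127 kJ mol⁻¹)
    (constants at 100 °C)

In north at 20.0 h, coupling partner is at 0% of its charge. Single product, over-reaction product, double product taken 2 times and tris adduct taken 3 times sum to 80.0%, near the ceiling. The neighbour flask is north with 0.040 M of substrate, and its ceiling is 200%. The same sum, with the partner left (4.62% of its charge) added, gives 200%. Its single product is 33.3%, less than its tris adduct at 42.6%.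

The readings were computed from invented constants.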